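**Plan**

- Retrosynthesis cuts, in this order: the lactone bond O1–C2 (back to a 3,3-diarylpropanoic acid); the pyranone bonds C4'–C5' and O1'–C2' (back to an aryl methyl ketone and a malonyl unit); C4a–C5 and C6–C7 of the benzene ring; last the C4–aryl bond.
- Enabling feature: ring C4a–C5–C6–C7–C8–C8a of the chroman-2-one has oxygen on C7 and C8a (meta), C8–H between them, the acyl-level carbon C6' on C6 and a methyl group on C5. C7–C8–C8a–C4a is thus a 1-methoxy-1,3-bis(silyloxy)diene and C5–C6 with their substituents a but-2-ynoyl unit.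
- Forward: the aryl group is added to a C5 lactone, the chain is lengthened by two carbons to a beta-keto ester and silylated to the diene. The benzene ring forms by (4+2) cycloaddition with pent-3-yn-2-one, then the pyranone ring from the acetyl group, and the lactone ring closes last.
- Stereochemistry: the single centre C4 is set in step 1 by rhodium/(S)-BINAP conjugate arylation and is never alpha to a carbonyl group afterwards.

Key step: step 7

Assumption: the SMILES is read as the (4R) enantiomer. Unprimed locants are those of the chroman-2-one core, primed locants those of the pyranone. TBS = tert-butyldimethylsilyl, TMS = trimethylsilyl. The S-to-R change of descriptor in step 7 is a priority change only (the new arene outranks the silyloxyphenyl group); no bond at the centre is touched.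

**Route**

Step 1
Reactants: 1 4-(TBS-oxy)phenylboronic acid; 2 5,6-dihydro-2H-pyran-2-one
Product: 3 (4S)-4-[4-(TBS-oxy)phenyl]tetrahydro-2H-pyran-2-one
Conditions: [Rh(OH)((S)-BINAP)]2 (1.5 mol %), 1 (2 equiv), dioxane/H2O 10:1, 35 °C
Reagents that add atoms: none
Why: Hayashi–Miyaura rhodium-catalysed asymmetric 1,4-addition, in which the aryl–rhodium species carrying (S)-BINAP inserts the lactone C=C from the face this ligand selects with cyclic enones and unsaturated lactones, should set the only stereocentre as 4S before water releases the product.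

Step 2
Reactants: 3 (4S)-4-aryl lactone
Product: 4 (3S)-5-hydroxy-N-methoxy-N-methyl-3-[4-(TBS-oxy)phenyl]pentanamide
Conditions: MeNH(OMe)·HCl (2.5 equiv), iPrMgCl (5 equiv), THF, −20 → 0 °C; aq. NH4Cl
Reagents that add atoms: N,O-dimethylhydroxylamine hydrochloride, CNOC.Cl
Why: Weinreb aminolysis of the lactone by the chloromagnesium amide opens the ring at the acyl carbon, frees the primary alcohol and leaves the stereocentre untouched.

Step 3
Reactants: 4 hydroxy Weinreb amide
Product: 5 (3S)-5-(TBS-oxy)-N-methoxy-N-methyl-3-[4-(TBS-oxy)phenyl]pentanamide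
Conditions: TBSCl (1.2 equiv), imidazole (2 equiv), CH2Cl2, 0 → 20 °C
Reagents that add atoms: tert-butyldimethylsilyl chloride, CC(C)(C)[Si](C)(C)Cl
Why: Standard silylation of a primary alcohol stops relactonisation and gives a chain end without acidic hydrogen, so that later enolisations have a single site.

Step 4
Reactants: 5 silylated Weinreb amide; 6 methyl acetate
Product: 7 methyl (5S)-7-(TBS-oxy)-5-[4-(TBS-oxy)phenyl]-3-oxoheptanoate
Conditions: 6 (3 equiv), LiN(iPr)2 (3 equiv), THF, −78 °C; then 5, −78 → −40 °C; aq. NH4Cl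
Reagents that add atoms: none
Why: Claisen-type acylation of the lithium enolate of methyl acetate by a Weinreb amide, whose chelated tetrahedral adduct persists until work-up, should give the beta-keto ester without over-addition.

Step 5
Reactants: 7 beta-keto ester
Product: 8 methyl (2E,5S)-7-(TBS-oxy)-5-[4-(TBS-oxy)phenyl]-3-(TMS-oxy)hept-2-enoate (double-bond isomers converge in step 6)
Conditions: Me3SiCl (1.5 equiv), Et3N (1.6 equiv), toluene, 20 °C, 48 h; filtration under argon
Reagents that add atoms: trimethylsilyl chloride, C[Si](C)(C)Cl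
Why: O-Silylation of the enol form of a beta-keto ester with silyl chloride and amine base is the first stage of the standard two-stage preparation of 1-alkoxy-1,3-bis(silyloxy)dienes.

Step 6
Reactants: 8 beta-silyloxy enoate
Product: 9 (1Z,3Z,5S)-7-(TBS-oxy)-5-[4-(TBS-oxy)phenyl]-1-methoxy-1,3-bis(TMS-oxy)hepta-1,3-diene
Conditions: LiN(iPr)2 (1.2 equiv), THF, −78 °C; Me3SiCl (1.3 equiv), −78 → 20 °C; pentane, filtration under argon, used at once
Reagents that add atoms: trimethylsilyl chloride, C[Si](C)(C)Cl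
Why: Gamma-deprotonation of the beta-silyloxy enoate (the only acidic site) and O-silylation of the dienolate is the second stage of that preparation and should give the 3Z diene with the stereogenic carbon on the outside of the diene.

Step 7
Reactants: 9 bis(silyloxy)diene; 10 pent-3-yn-2-one
Product: 13 1-{3-[(1R)-3-(TBS-oxy)-1-[4-(TBS-oxy)phenyl]propyl]-4,6-dihydroxy-2-methylphenyl}ethanone, via cyclohexa-1,4-diene cycloadduct 11 (not isolated), via bis(trimethylsilyl) aryl ether 12 (not isolated)
Conditions: 10 (2 equiv), toluene, sealed tube, 20 → 90 °C, no Lewis acid; then 0.5 M HCl, THF/H2O, 0 °C, 10 min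
Reagents that add atoms: none
Why: The electron-rich diene 9 and the ynone 10 combine in a normal-demand Diels–Alder reaction (concerted but asynchronous, or Mukaiyama–Michael addition followed by closure of the allenolate onto the ketene acetal carbon) that forms C4a–C5 and C6–C7 and gives cyclohexa-1,4-diene 11; loss of methanol across C7 and C4a aromatises it to 12, and cold dilute acid removes the two aryl TMS groups while both TBS ethers stay. The closest known reaction type is the cycloaddition of 1-alkoxy-1,3-bis(silyloxy)buta-1,3-dienes and Brassard-type dienes with acetylenic ketones and esters, which gives resorcinols and salicylates. The one new ring, the benzene ring C4a–C5–C6–C7–C8–C8a, closes intermolecularly in a (4+2) mode with both bonds made in one operation. No lasting stereocentre is formed, since the sp3 ring carbons of 11 are lost on aromatisation; the existing centre is not enolisable and, in the 3Z diene, lies out of reach of a 1,5-hydrogen shift, so it should be carried through unchanged. The step needs regioselectivity: the largest HOMO coefficient sits on the gamma terminus of 9 and the largest LUMO coefficient on the ynone beta carbon, so C4a bonds to the methyl-bearing carbon and the acetal carbon to the acyl-bearing carbon, which places the C7 oxygen ortho and the C8a oxygen para to the acetyl group. Working without a Lewis acid avoids attack at the ketone carbonyl, which would lead to the isomeric (3+3) product.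

Step 8
Reactants: 13 acetyl resorcinol
Product: 14 1-{3-[(1R)-3-(TBS-oxy)-1-[4-(TBS-oxy)phenyl]propyl]-4,6-bis(TBS-oxy)-2-methylphenyl}-1-(TBS-oxy)ethene
Conditions: TBSOTf (3.6 equiv), Et3N (5 equiv), CH2Cl2, −78 → 0 °C
Reagents that add atoms: tert-butyldimethylsilyl trifluoromethanesulfonate, CC(C)(C)[Si](C)(C)OS(=O)(=O)C(F)(F)F
Why: Silyl triflate and amine base silylate both phenols and convert the methyl ketone, the only carbonyl group present, into its silyl enol ether (soft enolisation), so one operation protects the arene oxygens and activates the acetyl group.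

Step 9
Reactants: 14 silyl enol ether; 15 malonyl dichloride
Product: 17 6-{3-[(1R)-3-(TBS-oxy)-1-[4-(TBS-oxy)phenyl]propyl]-4,6-bis(TBS-oxy)-2-methylphenyl}-4-hydroxy-2H-pyran-2-one, via 3,5-dioxopentanoyl chloride 16 (not isolated)
Conditions: 15 (1.1 equiv), Et2O, −78 → 20 °C; pH 4 buffer work-up
Reagents that add atoms: none
Why: Effenberger pyranone synthesis, in which the silyl enol ether is C-acylated by malonyl dichloride and the enolised 3,5-dioxo acid chloride closes through oxygen to the 4-hydroxy-2-pyranone, while the silyl group on the C7 oxygen blocks the competing chromone closure.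

Step 10
Reactants: 17 4-hydroxy-2-pyranone
Product: 18 6-{3-[(1R)-3-(TBS-oxy)-1-[4-(TBS-oxy)phenyl]propyl]-4,6-bis(TBS-oxy)-2-methylphenyl}-4-methoxy-2H-pyran-2-one
Conditions: Me2SO4 (1.3 equiv), K2CO3 (1.5 equiv), dry acetone, 20 °C
Reagents that add atoms: dimethyl sulfate, COS(=O)(=O)OC
Why: O-Alkylation of the vinylogous acid with the hard electrophile dimethyl sulfate and carbonate in acetone is the established way to 4-methoxy-2-pyranones, and no free phenol is present to compete.

Step 11
Reactants: 18 4-methoxy-2-pyranone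
Product: 19 6-{3-[(1R)-3-hydroxy-1-[4-(TBS-oxy)phenyl]propyl]-4,6-bis(TBS-oxy)-2-methylphenyl}-4-methoxy-2H-pyran-2-one
Conditions: camphor-10-sulfonic acid (0.1 equiv), MeOH/CH2Cl2 1:1, 0 °C
Reagents that add atoms: none
Why: Acid-catalysed methanolysis removes a primary alkyl silyl ether much faster than aryl silyl ethers, which are the acid-stable ones.

Step 12
Reactants: 19 primary alcohol
Product: 21 (3R)-3-[2,4-bis(TBS-oxy)-5-(4-methoxy-2-oxo-2H-pyran-6-yl)-6-methylphenyl]-3-[4-(TBS-oxy)phenyl]propanoic acid, via aldehyde 20 (not isolated)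
Conditions: TEMPO (0.2 equiv), PhI(OAc)2 (2.5 equiv), MeCN/H2O 1:1, 20 °C
Reagents that add atoms: water, O
Why: Nitroxyl-catalysed oxidation with PhI(OAc)2 in aqueous acetonitrile takes a primary alcohol through the aldehyde hydrate to the carboxylic acid, and with every phenol oxygen silylated the arenes should not be oxidised.

Step 13
Reactants: 21 silylated propanoic acid
Product: 23 (4R)-7-hydroxy-4-(4-hydroxyphenyl)-6-(4-methoxy-2-oxo-2H-pyran-6-yl)-5-methylchroman-2-one, via triphenol seco acid 22 (not isolated)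
Conditions: HF·pyridine (excess), THF, 0 → 20 °C; then CF3CO2H (cat.), CH2Cl2, 20 °C
Reagents that add atoms: none
Why: Fluoride-mediated cleavage of the three aryl silyl ethers followed by acid-catalysed lactonisation, in which the C8a phenol, the only one within reach of the carboxyl group, closes the six-membered ring with help from the flanking C5 methyl and C4 aryl groups, should give the target with C4 untouched.

**Compound list**

1 | 4-(tert-butyldimethylsilyloxy)phenylboronic acid | OB(O)c1ccc(O[Si](C)(C)C(C)(C)C)cc1 | starting material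
2 | 5,6-dihydro-2H-pyran-2-one | O=C1C=CCCO1 | starting material
3 | (4S)-4-[4-(tert-butyldimethylsilyloxy)phenyl]tetrahydro-2H-pyran-2-one | O=C1C[C@@H](c2ccc(O[Si](C)(C)C(C)(C)C)cc2)CCO1 | intermediate
4 | (3S)-5-hydroxy-N-methoxy-N-methyl-3-[4-(tert-butyldimethylsilyloxy)phenyl]pentanamide | CON(C)C(=O)C[C@@H](c1ccc(O[Si](C)(C)C(C)(C)C)cc1)CCO | intermediate
5 | (3S)-5-(tert-butyldimethylsilyloxy)-N-methoxy-N-methyl-3-[4-(tert-butyldimethylsilyloxy)phenyl]pentanamide | CON(C)C(=O)C[C@@H](c1ccc(O[Si](C)(C)C(C)(C)C)cc1)CCO[Si](C)(C)C(C)(C)C | intermediate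
6 | methyl acetate | COC(C)=O | starting material
7 | methyl (5S)-7-(tert-butyldimethylsilyloxy)-5-[4-(tert-butyldimethylsilyloxy)phenyl]-3-oxoheptanoate | COC(=O)CC(=O)C[C@@H](c1ccc(O[Si](C)(C)C(C)(C)C)cc1)CCO[Si](C)(C)C(C)(C)C | intermediate
8 | methyl (2E,5S)-7-(tert-butyldimethylsilyloxy)-5-[4-(tert-butyldimethylsilyloxy)phenyl]-3-(trimethylsilyloxy)hept-2-enoate | COC(=O)/C=C(/O[Si](C)(C)C)C[C@@H](c1ccc(O[Si](C)(C)C(C)(C)C)cc1)CCO[Si](C)(C)C(C)(C)C | intermediate
9 | (1Z,3Z,5S)-7-(tert-butyldimethylsilyloxy)-5-[4-(tert-butyldimethylsilyloxy)phenyl]-1-methoxy-1,3-bis(trimethylsilyloxy)hepta-1,3-diene | CO/C(O[Si](C)(C)C)=C/C(/O[Si](C)(C)C)=C/[C@@H](c1ccc(O[Si](C)(C)C(C)(C)C)cc1)CCO[Si](C)(C)C(C)(C)C | intermediate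
10 | pent-3-yn-2-one | CC#CC(C)=O | starting material
11 | 1-{3-[(1S)-3-(tert-butyldimethylsilyloxy)-1-[4-(tert-butyldimethylsilyloxy)phenyl]propyl]-6-methoxy-2-methyl-4,6-bis(trimethylsilyloxy)cyclohexa-1,4-dien-1-yl}ethanone (ring centres undefined) | COC1(O[Si](C)(C)C)C=C(O[Si](C)(C)C)C([C@@H](c2ccc(O[Si](C)(C)C(C)(C)C)cc2)CCO[Si](C)(C)C(C)(C)C)C(C)=C1C(C)=O | intermediate (not isolated)
12 | 1-{3-[(1R)-3-(tert-butyldimethylsilyloxy)-1-[4-(tert-butyldimethylsilyloxy)phenyl]propyl]-2-methyl-4,6-bis(trimethylsilyloxy)phenyl}ethanone | CC(=O)c1c(O[Si](C)(C)C)cc(O[Si](C)(C)C)c(c1C)[C@@H](c1ccc(O[Si](C)(C)C(C)(C)C)cc1)CCO[Si](C)(C)C(C)(C)C | intermediate (not isolated)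
13 | 1-{3-[(1R)-3-(tert-butyldimethylsilyloxy)-1-[4-(tert-butyldimethylsilyloxy)phenyl]propyl]-4,6-dihydroxy-2-methylphenyl}ethanone | CC(=O)c1c(O)cc(O)c(c1C)[C@@H](c1ccc(O[Si](C)(C)C(C)(C)C)cc1)CCO[Si](C)(C)C(C)(C)C | intermediate
14 | 1-{3-[(1R)-3-(tert-butyldimethylsilyloxy)-1-[4-(tert-butyldimethylsilyloxy)phenyl]propyl]-4,6-bis(tert-butyldimethylsilyloxy)-2-methylphenyl}-1-(tert-butyldimethylsilyloxy)ethene | C=C(O[Si](C)(C)C(C)(C)C)c1c(O[Si](C)(C)C(C)(C)C)cc(O[Si](C)(C)C(C)(C)C)c(c1C)[C@@H](c1ccc(O[Si](C)(C)C(C)(C)C)cc1)CCO[Si](C)(C)C(C)(C)C | intermediate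
15 | malonyl dichloride | O=C(Cl)CC(=O)Cl | starting material
16 | 5-{3-[(1R)-3-(tert-butyldimethylsilyloxy)-1-[4-(tert-butyldimethylsilyloxy)phenyl]propyl]-4,6-bis(tert-butyldimethylsilyloxy)-2-methylphenyl}-3,5-dioxopentanoyl chloride | O=C(Cl)CC(=O)CC(=O)c1c(O[Si](C)(C)C(C)(C)C)cc(O[Si](C)(C)C(C)(C)C)c(c1C)[C@@H](c1ccc(O[Si](C)(C)C(C)(C)C)cc1)CCO[Si](C)(C)C(C)(C)C | intermediate (not isolated)
17 | 6-{3-[(1R)-3-(tert-butyldimethylsilyloxy)-1-[4-(tert-butyldimethylsilyloxy)phenyl]propyl]-4,6-bis(tert-butyldimethylsilyloxy)-2-methylphenyl}-4-hydroxy-2H-pyran-2-one | Oc1cc(-c2c(O[Si](C)(C)C(C)(C)C)cc(O[Si](C)(C)C(C)(C)C)c(c2C)[C@@H](c2ccc(O[Si](C)(C)C(C)(C)C)cc2)CCO[Si](C)(C)C(C)(C)C)oc(=O)c1 | intermediate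
18 | 6-{3-[(1R)-3-(tert-butyldimethylsilyloxy)-1-[4-(tert-butyldimethylsilyloxy)phenyl]propyl]-4,6-bis(tert-butyldimethylsilyloxy)-2-methylphenyl}-4-methoxy-2H-pyran-2-one | COc1cc(-c2c(O[Si](C)(C)C(C)(C)C)cc(O[Si](C)(C)C(C)(C)C)c(c2C)[C@@H](c2ccc(O[Si](C)(C)C(C)(C)C)cc2)CCO[Si](C)(C)C(C)(C)C)oc(=O)c1 | intermediate
19 | 6-{3-[(1R)-3-hydroxy-1-[4-(tert-butyldimethylsilyloxy)phenyl]propyl]-4,6-bis(tert-butyldimethylsilyloxy)-2-methylphenyl}-4-methoxy-2H-pyran-2-one | COc1cc(-c2c(O[Si](C)(C)C(C)(C)C)cc(O[Si](C)(C)C(C)(C)C)c(c2C)[C@@H](c2ccc(O[Si](C)(C)C(C)(C)C)cc2)CCO)oc(=O)c1 | intermediate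
20 | (3R)-3-[2,4-bis(tert-butyldimethylsilyloxy)-5-(4-methoxy-2-oxo-2H-pyran-6-yl)-6-methylphenyl]-3-[4-(tert-butyldimethylsilyloxy)phenyl]propanal | COc1cc(-c2c(O[Si](C)(C)C(C)(C)C)cc(O[Si](C)(C)C(C)(C)C)c(c2C)[C@@H](c2ccc(O[Si](C)(C)C(C)(C)C)cc2)CC=O)oc(=O)c1 | intermediate (not isolated)
21 | (3R)-3-[2,4-bis(tert-butyldimethylsilyloxy)-5-(4-methoxy-2-oxo-2H-pyran-6-yl)-6-methylphenyl]-3-[4-(tert-butyldimethylsilyloxy)phenyl]propanoic acid | COc1cc(-c2c(O[Si](C)(C)C(C)(C)C)cc(O[Si](C)(C)C(C)(C)C)c(c2C)[C@@H](c2ccc(O[Si](C)(C)C(C)(C)C)cc2)CC(=O)O)oc(=O)c1 | intermediate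
22 | (3R)-3-[2,4-dihydroxy-5-(4-methoxy-2-oxo-2H-pyran-6-yl)-6-methylphenyl]-3-(4-hydroxyphenyl)propanoic acid | COc1cc(-c2c(O)cc(O)c(c2C)[C@@H](c2ccc(O)cc2)CC(=O)O)oc(=O)c1 | intermediate (not isolated)
23 | (4R)-7-hydroxy-4-(4-hydroxyphenyl)-6-(4-methoxy-2-oxo-2H-pyran-6-yl)-5-methylchroman-2-one | COc1cc(-c2c(O)cc3c(c2C)[C@@H](c2ccc(O)cc2)CC(=O)O3)oc(=O)c1 | target

**Totals**

Total step count: 13. Longest linear sequence: 13 steps (1 and 2 to 23).

**Steps most likely to fail**

Step 7. Both bond-forming termini are hindered (a branched substituent on the diene terminus, a methyl group on the ynone beta carbon), so the cycloaddition may be outrun by protodesilylation of the diene through the methanol set free, or by polymerisation of the ynone. The fallback sets out from 9 and changes the two-carbon partner to an allene. Penta-3,4-dien-2-one F1 is made by Dess–Martin oxidation of pent-4-yn-2-ol and isomerisation of the crude ynone with triethylamine, and is used fresh. It offers an unsubstituted sp carbon to the diene terminus and is the stronger acceptor. Cycloaddition across its conjugated double bond at 20–60 °C should give, with the same orientation, the 5-methylidene cycloadduct F2. Dilute acid then eliminates methanol, moves the exocyclic double bond into the ring and removes the TMS groups. The route is rejoined at 13.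

Step 9. A second malonyl unit may acylate the hydroxypyranone as it forms, or the hydrogen chloride set free may remove silyl groups and open the way to O-acylation and chromone closure. The fallback sets out from 13 and builds the pyranone through anions, one carbonyl group at a time. TBSOTf with 2,6-lutidine silylates both phenols to the bis(silyloxy) aryl methyl ketone F3. Its lithium enolate (LiN(SiMe3)2, THF, −78 °C) is C-acetylated with N-acetylimidazole to the 1-aryl-butane-1,3-dione F4. The dianion of F4 (LiN(iPr)2, 3 equiv) is carboxylated at the terminal carbon with CO2 to the 5-aryl-3,5-dioxopentanoic acid F5. Cyclodehydration with acetic anhydride or a carbodiimide closes the 4-hydroxy-2-pyranone. The route is rejoined at 17.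

Step 1. Protodeboronation of the electron-rich boronic acid and hydrolytic opening of the lactone may outrun the slow insertion, and any ligand-free rhodium would erode the enantiomeric purity. The fallback sets out from 1 and moves the arylation to an acyclic acceptor that cannot be hydrolysed. (E)-5-(TBS-oxy)-N-methoxy-N-methylpent-2-enamide F6 is prepared by Horner–Wadsworth–Emmons reaction of 3-(TBS-oxy)propanal with diethyl [2-(methoxy(methyl)amino)-2-oxoethyl]phosphonate. Rhodium-catalysed asymmetric 1,4-addition of 1 to F6 uses [RhCl(C2H4)2]2 with a chiral 2,5-diphenylbicyclo[2.2.2]octa-2,5-diene ligand and KOH (cat.) in dioxane/H2O at 30 °C. The ligand enantiomer is chosen to deliver the (3S) amide. This gives the silylated Weinreb amide directly, and the route is rejoined at 5.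

**Further compounds**

F1 | step 7 | penta-3,4-dien-2-one | CC(=O)C=C=C
F2 | step 7 | 1-{3-[(1S)-3-(tert-butyldimethylsilyloxy)-1-[4-(tert-butyldimethylsilyloxy)phenyl]propyl]-6-methoxy-2-methylidene-4,6-bis(trimethylsilyloxy)cyclohex-4-en-1-yl}ethanone (ring centres undefined) | COC1(O[Si](C)(C)C)C=C(O[Si](C)(C)C)C([C@@H](c2ccc(O[Si](C)(C)C(C)(C)C)cc2)CCO[Si](C)(C)C(C)(C)C)C(=C)C1C(C)=O
F3 | step 9 | 1-{3-[(1R)-3-(tert-butyldimethylsilyloxy)-1-[4-(tert-butyldimethylsilyloxy)phenyl]propyl]-4,6-bis(tert-butyldimethylsilyloxy)-2-methylphenyl}ethanone | CC(=O)c1c(O[Si](C)(C)C(C)(C)C)cc(O[Si](C)(C)C(C)(C)C)c(c1C)[C@@H](c1ccc(O[Si](C)(C)C(C)(C)C)cc1)CCO[Si](C)(C)C(C)(C)C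
F4 | step 9 | 1-{3-[(1R)-3-(tert-butyldimethylsilyloxy)-1-[4-(tert-butyldimethylsilyloxy)phenyl]propyl]-4,6-bis(tert-butyldimethylsilyloxy)-2-methylphenyl}butane-1,3-dione | CC(=O)CC(=O)c1c(O[Si](C)(C)C(C)(C)C)cc(O[Si](C)(C)C(C)(C)C)c(c1C)[C@@H](c1ccc(O[Si](C)(C)C(C)(C)C)cc1)CCO[Si](C)(C)C(C)(C)C
F5 | step 9 | 5-{3-[(1R)-3-(tert-butyldimethylsilyloxy)-1-[4-(tert-butyldimethylsilyloxy)phenyl]propyl]-4,6-bis(tert-butyldimethylsilyloxy)-2-methylphenyl}-3,5-dioxopentanoic acid | OC(=O)CC(=O)CC(=O)c1c(O[Si](C)(C)C(C)(C)C)cc(O[Si](C)(C)C(C)(C)C)c(c1C)[C@@H](c1ccc(O[Si](C)(C)C(C)(C)C)cc1)CCO[Si](C)(C)C(C)(C)C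
F6 | step 1 | (E)-5-(tert-butyldimethylsilyloxy)-N-methoxy-N-methylpent-2-enamide | CON(C)C(=O)/C=C/CCO[Si](C)(C)C(C)(C)C
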